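The lactone ring oxygen and carbonyl carbon (O1 and C2 of the butyrolactone, with the exocyclic oxygen) are read as one latent CO2 inserted between the α-carbon (C3) and the OCH2 carbon (C5). The precursor is an (E)-styrene: the dihydrobenzofuran arene (ring A) is conjugated to the future α-carbon, and the adjacent allylic stereocentre carries the ring-B benzyl group and a CH2Cl arm. Formate-derived CO2 radical anion adds at the styrene carbon remote from ring A (new C–C bond), and the carboxylate displaces chloride (new CH2–O bond), closing the lactone in one pot. Both aryl units come from one anti-aldol diol; an auxiliary alkylation and a Heck coupling assemble the styrene.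

Key step: step 17

Abbreviations and locants: TBS = tert-butyldimethylsilyl. Lactone locants: O1, C2 (C=O), C3 (α), C4 (β), C5 (OCH2). ArA = (2R,3S)-2-[4-(TBS-oxy)-3-methoxyphenyl]-3-[(TBS-oxy)methyl]-7-methoxy-2,3-dihydro-1-benzofuran-5-yl. ArB = 4-(TBS-oxy)-3-methoxy-5-{(4S,5S)-2,2-di-tert-butyl-4-[4-(TBS-oxy)-3-methoxyphenyl]-1,3,2-dioxasilinan-5-yl}phenyl.

Remark on the chemistry: the 3,4-trans dibenzyl lactone is taken to be the thermodynamically preferred C3 epimer, as for trans-2,3-disubstituted γ-butyrolactones in general, so C3 is set by base equilibration.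

Step 1
Reactants: 1 2-allyl-6-methoxyphenol (o-eugenol)
Product: 2 2-allyl-4-bromo-6-methoxyphenol
Conditions: N-bromosuccinimide (1.0 equiv), MeCN, −20 to 0 °C, dark
Reagents that add atoms: N-bromosuccinimide, O=C1CCC(=O)N1Br
Why: Electrophilic aromatic bromination goes para to the free phenol (both ortho positions are occupied), and at low temperature the activated guaiacol ring should react faster than the allyl double bond.

Step 2
Reactants: 2 2-allyl-4-bromo-6-methoxyphenol
Product: 3 (2-allyl-4-bromo-6-methoxyphenoxy)(tert-butyl)dimethylsilane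
Conditions: TBSCl, imidazole, DMF, rt
Reagents that add atoms: tert-butyldimethylsilyl chloride, C[Si](C)(Cl)C(C)(C)C
Why: Imidazole-promoted O-silylation masks the phenol against the oxidants and bases that follow.

Step 3
Reactants: 3 (2-allyl-4-bromo-6-methoxyphenoxy)(tert-butyl)dimethylsilane
Product: 5 2-[5-bromo-2-(TBS-oxy)-3-methoxyphenyl]acetic acid, via arylacetaldehyde 4 (not isolated)
Conditions: O3, acetone–H2O (95:5), 0 °C; then NaClO2, NaH2PO4, rt
Reagents that add atoms: ozone, [O-][O+]=O; sodium chlorite, [Na+].[O-]Cl=O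
Why: Ozonolysis of the terminal alkene in wet acetone gives the aldehyde directly, and the co-formed hydrogen peroxide scavenges hypochlorite in the Pinnick oxidation, so the enolisable arylacetaldehyde is never isolated.

Step 4
Reactants: 5 2-[5-bromo-2-(TBS-oxy)-3-methoxyphenyl]acetic acid; 6 (S)-4-benzyl-1,3-oxazolidin-2-one
Product: 8 (S)-4-benzyl-3-{[5-bromo-2-(TBS-oxy)-3-methoxyphenyl]acetyl}-1,3-oxazolidin-2-one, via mixed pivalic anhydride 7 (not isolated)
Conditions: t-BuCOCl, Et3N, THF, −20 °C; then LiCl, 6, −20 °C to rt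
Reagents that add atoms: none
Why: LiCl-promoted N-acylation of the oxazolidinone by the mixed anhydride attaches the Evans auxiliary without strong base.

Step 5
Reactants: 8 (S)-4-benzyl-3-{[5-bromo-2-(TBS-oxy)-3-methoxyphenyl]acetyl}-1,3-oxazolidin-2-one; 9 4-(TBS-oxy)-3-methoxybenzaldehyde
Product: 11 (S)-4-benzyl-3-{(2R,3S)-2-[5-bromo-2-(TBS-oxy)-3-methoxyphenyl]-3-hydroxy-3-[4-(TBS-oxy)-3-methoxyphenyl]propanoyl}-1,3-oxazolidin-2-one, via O-trimethylsilyl aldol ether 10 (not isolated)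
Conditions: MgCl2 (20 mol %), Et3N, Me3SiCl, EtOAc, rt; then CF3CO2H (cat.), MeOH, rt
Reagents that add atoms: none
Why: In the Evans magnesium-catalysed anti-aldol reaction the chelated Z-magnesium enolate is attacked by the non-enolisable aldehyde on the face opposite the 4-benzyl group through a boat transition state, and O-silylation makes the addition irreversible, which should give the anti (2R,3S) adduct.

Step 6
Reactants: 11 anti-aldol imide
Product: 12 (1S,2S)-2-[5-bromo-2-(TBS-oxy)-3-methoxyphenyl]-1-[4-(TBS-oxy)-3-methoxyphenyl]propane-1,3-diol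
Conditions: NaBH4, THF–H2O, 0 °C to rt
Reagents that add atoms: none
Why: Borohydride reduction of the activated imide carbonyl releases the 1,3-diol and the auxiliary under conditions too mild to epimerise the benzylic α-centre.

Step 7
Reactants: 12 (1S,2S)-diol
Product: 14 4-[(2R,3S)-5-bromo-3-(hydroxymethyl)-7-methoxy-2,3-dihydro-1-benzofuran-2-yl]-2-methoxyphenol, via tetraol 13 (not isolated)
Conditions: Bu4NF, THF, 0 °C; then HCl (4 M in 1,4-dioxane), rt
Reagents that add atoms: none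
Why: Fluoride frees both phenols, and acid then ionises the benzylic carbinol to a para-hydroxybenzyl cation (quinone methide) that the ortho phenol captures in a 5-exo closure, which is stereoconvergent to the trans-2,3-dihydrobenzofuran (C2 becomes R, C3 stays S).

Step 8
Reactants: 14 dihydrobenzofuran phenol-alcohol
Product: 15 ArA–Br, tert-butyl(4-{(2R,3S)-5-bromo-3-[(TBS-oxy)methyl]-7-methoxy-2,3-dihydro-1-benzofuran-2-yl}-2-methoxyphenoxy)dimethylsilane
Conditions: TBSCl (2.5 equiv), imidazole, DMF, rt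
Reagents that add atoms: tert-butyldimethylsilyl chloride, C[Si](C)(Cl)C(C)(C)C
Why: Silylation of the phenol and the primary alcohol removes the O–H groups that could quench radicals or compete as nucleophiles later.

Step 9
Reactants: 12 (1S,2S)-diol
Product: 16 (4S,5S)-5-[5-bromo-2-(TBS-oxy)-3-methoxyphenyl]-2,2-di-tert-butyl-4-[4-(TBS-oxy)-3-methoxyphenyl]-1,3,2-dioxasilinane
Conditions: t-Bu2Si(OTf)2, 2,6-lutidine, CH2Cl2, 0 °C
Reagents that add atoms: di-tert-butylsilyl bis(trifluoromethanesulfonate), CC(C)(C)[Si](OS(=O)(=O)C(F)(F)F)(OS(=O)(=O)C(F)(F)F)C(C)(C)C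
Why: The 1,3-diol closes a six-membered silylene that protects both hydroxyl groups without acid and is removable by fluoride.

Step 10
Reactants: 16 silylene aryl bromide
Product: 18 ArB–CH2OH, via aryl aldehyde 17 (not isolated)
Conditions: n-BuLi, THF, −78 °C; DMF, −78 to 0 °C; then MeOH, NaBH4, 0 °C
Reagents that add atoms: N,N-dimethylformamide, CN(C)C=O
Why: Bromine–lithium exchange is faster than any deprotonation at −78 °C, the aryllithium is formylated by DMF, and the aldehyde is reduced in the same flask to the benzylic alcohol.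

Step 11
Reactants: 18 ArB–CH2OH
Product: 19 ArB–CH2Br
Conditions: CBr4, PPh3, CH2Cl2, 0 °C
Reagents that add atoms: carbon tetrabromide, BrC(Br)(Br)Br
Why: The Appel reaction converts the benzylic alcohol to the bromide under neutral conditions that spare the silyl ethers and the silylene.

Step 12
Reactants: 6 (S)-4-benzyl-1,3-oxazolidin-2-one; 20 (E)-but-2-enoyl chloride
Product: 21 (S)-4-benzyl-3-[(E)-but-2-enoyl]-1,3-oxazolidin-2-one
Conditions: n-BuLi, THF, −78 °C; then 20, −78 to 0 °C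
Reagents that add atoms: none
Why: N-Acylation of the lithiated oxazolidinone with the acid chloride is the standard entry to the crotonyl imide.

Step 13
Reactants: 21 crotonyl imide; 19 ArB–CH2Br
Product: 22 (S)-4-benzyl-3-[(2S)-2-(ArB-methyl)but-3-enoyl]-1,3-oxazolidin-2-one
Conditions: NaN(SiMe3)2, THF, −78 °C; then 19, −78 to −40 °C; AcOH quench
Reagents that add atoms: none
Why: In this deconjugative Evans alkylation, γ-deprotonation gives the chelated Z-dienolate, which the benzylic bromide alkylates at the α-carbon on the face opposite the 4-benzyl group, setting the (S) centre that becomes lactone C4.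

Step 14
Reactants: 22 alkylated imide
Product: 23 (2S)-2-(ArB-methyl)but-3-en-1-ol
Conditions: NaBH4, THF–H2O, 0 °C to rt
Reagents that add atoms: none
Why: Mild borohydride cleavage of the imide gives the primary alcohol and returns the auxiliary without moving the β,γ-double bond or the α-centre.

Step 15
Reactants: 23 homoallylic alcohol
Product: 24 (3S)-3-(ArB-methyl)-4-chlorobut-1-ene
Conditions: PPh3, N-chlorosuccinimide, THF, 0 °C to rt
Reagents that add atoms: N-chlorosuccinimide, O=C1CCC(=O)N1Cl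
Why: Appel-type chlorination displaces the alkoxyphosphonium at the primary carbon, so the adjacent stereocentre is untouched.

Step 16
Reactants: 15 ArA–Br; 24 (3S)-3-(ArB-methyl)-4-chlorobut-1-ene
Product: 25 (1E,3S)-1-ArA-3-(ArB-methyl)-4-chlorobut-1-ene
Conditions: Pd2(dba)3 (2.5 mol %), [(t-Bu)3PH]BF4 (10 mol %), Cy2NMe, 1,4-dioxane, 70 °C
Reagents that add atoms: none
Why: In this Heck reaction the bulky electron-rich phosphine lets zerovalent palladium insert into the electron-rich aryl bromide, the allylic branching steers the aryl group to the terminal alkene carbon, and β-hydride elimination toward the benzylic hydrogen gives the conjugated E-styrene while the primary alkyl chloride stays inert.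

Step 17
Reactants: 25 (1E,3S)-1-ArA-3-(ArB-methyl)-4-chlorobut-1-ene
Product: 28 (3S,4S)-3-(ArA-methyl)-4-(ArB-methyl)oxolan-2-one, via potassium γ-chloro carboxylate 26 (not isolated), via lactone C3-epimer mixture 27 (not isolated)
Conditions: HCO2K (3 equiv), 4CzIPN (2,4,5,6-tetra(carbazol-9-yl)isophthalonitrile, 2 mol %), i-Pr3SiSH (10 mol %), DMSO–THF, 450 nm LEDs, rt; then 50 °C; then DBU (2 equiv), 70 °C
Reagents that add atoms: potassium formate, [K+].[O-]C=O
Why: The excited photocatalyst generates a thiyl radical from the thiol cocatalyst, which abstracts the formyl hydrogen of formate; the resulting CO2 radical anion adds to the styrene carbon remote from ring A (the future C3) to give a ring-A-stabilised benzylic radical that takes a hydrogen atom back from the thiol in a radical chain, and the potassium carboxylate 26 then displaces the primary chloride to form the C5–O1 bond. The closest known reaction type is the photocatalytic anti-Markovnikov hydrocarboxylation of styrenes with formate, coupled here to an intramolecular carboxylate O-alkylation. The lactone ring closes in the 5-exo-tet mode, the carboxylate oxygen attacking the CH2Cl carbon. C4 is carried in from 25 and is not touched, whereas the new C3 centre is formed with little control in the radical addition and is then equilibrated by DBU through the lactone enolate to the thermodynamically preferred 3,4-trans (3S,4S) isomer. The step needs C–C bond formation at the alkene carbon remote from ring A, which conjugation with the arene secures, and it needs the chloride to survive until the carboxylate exists, which a primary β-branched alkyl chloride (slow toward formate at room temperature and a poor electron or halogen-atom acceptor) and a hindered, weakly nucleophilic thiol should allow.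

Step 18
Reactants: 28 fully silylated (3S,4S)-lactone
Product: 29 (3S,4S)-4-({4-hydroxy-3-[(1S,2S)-1,3-dihydroxy-1-(4-hydroxy-3-methoxyphenyl)propan-2-yl]-5-methoxyphenyl}methyl)-3-{[(2R,3S)-2-(4-hydroxy-3-methoxyphenyl)-3-(hydroxymethyl)-7-methoxy-2,3-dihydro-1-benzofuran-5-yl]methyl}oxolan-2-one (CNP0199264.1)
Conditions: HF·pyridine, excess pyridine, THF, 0 °C to rt
Reagents that add atoms: none
Why: Pyridine-buffered fluoride removes the three aryl silyl ethers, the primary silyl ether and the silylene in one operation, and the medium should be too weakly acidic to ionise the para-hydroxybenzylic alcohol of the open unit.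

Compound list
1 | 2-allyl-6-methoxyphenol (o-eugenol) | C=CCc1cccc(OC)c1O | starting material
2 | 2-allyl-4-bromo-6-methoxyphenol | C=CCc1cc(Br)cc(OC)c1O | intermediate
3 | (2-allyl-4-bromo-6-methoxyphenoxy)(tert-butyl)dimethylsilane | C=CCc1cc(Br)cc(OC)c1O[Si](C)(C)C(C)(C)C | intermediate
4 | 2-[5-bromo-2-(TBS-oxy)-3-methoxyphenyl]acetaldehyde (not isolated) | O=CCc1cc(Br)cc(OC)c1O[Si](C)(C)C(C)(C)C | intermediate
5 | 2-[5-bromo-2-(TBS-oxy)-3-methoxyphenyl]acetic acid | OC(=O)Cc1cc(Br)cc(OC)c1O[Si](C)(C)C(C)(C)C | intermediate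
6 | (S)-4-benzyl-1,3-oxazolidin-2-one | O=C1N[C@@H](Cc2ccccc2)CO1 | starting material
7 | mixed anhydride of 5 and pivalic acid (not isolated) | CC(C)(C)C(=O)OC(=O)Cc1cc(Br)cc(OC)c1O[Si](C)(C)C(C)(C)C | intermediate
8 | (S)-4-benzyl-3-{[5-bromo-2-(TBS-oxy)-3-methoxyphenyl]acetyl}-1,3-oxazolidin-2-one | O=C(Cc1cc(Br)cc(OC)c1O[Si](C)(C)C(C)(C)C)N1[C@@H](Cc2ccccc2)COC1=O | intermediate
9 | 4-(TBS-oxy)-3-methoxybenzaldehyde | COc1cc(C=O)ccc1O[Si](C)(C)C(C)(C)C | starting material
10 | O-trimethylsilyl ether of 11 (not isolated) | O=C([C@H](c1cc(Br)cc(OC)c1O[Si](C)(C)C(C)(C)C)[C@H](O[Si](C)(C)C)c1ccc(O[Si](C)(C)C(C)(C)C)c(OC)c1)N1[C@@H](Cc2ccccc2)COC1=O | intermediate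
11 | (S)-4-benzyl-3-{(2R,3S)-2-[5-bromo-2-(TBS-oxy)-3-methoxyphenyl]-3-hydroxy-3-[4-(TBS-oxy)-3-methoxyphenyl]propanoyl}-1,3-oxazolidin-2-one | O=C([C@H](c1cc(Br)cc(OC)c1O[Si](C)(C)C(C)(C)C)[C@H](O)c1ccc(O[Si](C)(C)C(C)(C)C)c(OC)c1)N1[C@@H](Cc2ccccc2)COC1=O | intermediate
12 | (1S,2S)-2-[5-bromo-2-(TBS-oxy)-3-methoxyphenyl]-1-[4-(TBS-oxy)-3-methoxyphenyl]propane-1,3-diol | OC[C@H](c1cc(Br)cc(OC)c1O[Si](C)(C)C(C)(C)C)[C@H](O)c1ccc(O[Si](C)(C)C(C)(C)C)c(OC)c1 | intermediate
13 | (1S,2S)-2-(5-bromo-2-hydroxy-3-methoxyphenyl)-1-(4-hydroxy-3-methoxyphenyl)propane-1,3-diol (not isolated) | OC[C@H](c1cc(Br)cc(OC)c1O)[C@H](O)c1ccc(O)c(OC)c1 | intermediate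
14 | 4-[(2R,3S)-5-bromo-3-(hydroxymethyl)-7-methoxy-2,3-dihydro-1-benzofuran-2-yl]-2-methoxyphenol | Brc1cc(OC)c2c(c1)[C@@H](CO)[C@H](c3ccc(O)c(OC)c3)O2 | intermediate
15 | ArA–Br (bis-TBS ether of 14) | Brc1cc(OC)c2c(c1)[C@@H](CO[Si](C)(C)C(C)(C)C)[C@H](c3ccc(O[Si](C)(C)C(C)(C)C)c(OC)c3)O2 | intermediate
16 | (4S,5S)-5-[5-bromo-2-(TBS-oxy)-3-methoxyphenyl]-2,2-di-tert-butyl-4-[4-(TBS-oxy)-3-methoxyphenyl]-1,3,2-dioxasilinane | Brc1cc(OC)c(O[Si](C)(C)C(C)(C)C)c(c1)[C@H]2CO[Si](C(C)(C)C)(C(C)(C)C)O[C@@H]2c3ccc(O[Si](C)(C)C(C)(C)C)c(OC)c3 | intermediate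
17 | ArB–CHO (not isolated) | O=Cc1cc(OC)c(O[Si](C)(C)C(C)(C)C)c(c1)[C@H]2CO[Si](C(C)(C)C)(C(C)(C)C)O[C@@H]2c3ccc(O[Si](C)(C)C(C)(C)C)c(OC)c3 | intermediate
18 | ArB–CH2OH | OCc1cc(OC)c(O[Si](C)(C)C(C)(C)C)c(c1)[C@H]2CO[Si](C(C)(C)C)(C(C)(C)C)O[C@@H]2c3ccc(O[Si](C)(C)C(C)(C)C)c(OC)c3 | intermediate
19 | ArB–CH2Br | BrCc1cc(OC)c(O[Si](C)(C)C(C)(C)C)c(c1)[C@H]2CO[Si](C(C)(C)C)(C(C)(C)C)O[C@@H]2c3ccc(O[Si](C)(C)C(C)(C)C)c(OC)c3 | intermediate
20 | (E)-but-2-enoyl chloride (crotonyl chloride) | C/C=C/C(=O)Cl | starting material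
21 | (S)-4-benzyl-3-[(E)-but-2-enoyl]-1,3-oxazolidin-2-one | C/C=C/C(=O)N1[C@@H](Cc2ccccc2)COC1=O | intermediate
22 | (S)-4-benzyl-3-[(2S)-2-(ArB-methyl)but-3-enoyl]-1,3-oxazolidin-2-one | C=C[C@H](Cc1cc(OC)c(O[Si](C)(C)C(C)(C)C)c(c1)[C@H]2CO[Si](C(C)(C)C)(C(C)(C)C)O[C@@H]2c3ccc(O[Si](C)(C)C(C)(C)C)c(OC)c3)C(=O)N4[C@@H](Cc5ccccc5)COC4=O | intermediate
23 | (2S)-2-(ArB-methyl)but-3-en-1-ol | C=C[C@H](Cc1cc(OC)c(O[Si](C)(C)C(C)(C)C)c(c1)[C@H]2CO[Si](C(C)(C)C)(C(C)(C)C)O[C@@H]2c3ccc(O[Si](C)(C)C(C)(C)C)c(OC)c3)CO | intermediate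
24 | (3S)-3-(ArB-methyl)-4-chlorobut-1-ene | C=C[C@H](Cc1cc(OC)c(O[Si](C)(C)C(C)(C)C)c(c1)[C@H]2CO[Si](C(C)(C)C)(C(C)(C)C)O[C@@H]2c3ccc(O[Si](C)(C)C(C)(C)C)c(OC)c3)CCl | intermediate
25 | (1E,3S)-1-ArA-3-(ArB-methyl)-4-chlorobut-1-ene | ClC[C@@H](Cc1cc(OC)c(O[Si](C)(C)C(C)(C)C)c(c1)[C@H]2CO[Si](C(C)(C)C)(C(C)(C)C)O[C@@H]2c3ccc(O[Si](C)(C)C(C)(C)C)c(OC)c3)/C=C/c4cc(OC)c5c(c4)[C@@H](CO[Si](C)(C)C(C)(C)C)[C@H](c6ccc(O[Si](C)(C)C(C)(C)C)c(OC)c6)O5 | intermediate
26 | potassium (3S)-2-(ArA-methyl)-3-(ArB-methyl)-4-chlorobutanoate, C2 epimers (not isolated) | [K+].[O-]C(=O)C(Cc1cc(OC)c2c(c1)[C@@H](CO[Si](C)(C)C(C)(C)C)[C@H](c3ccc(O[Si](C)(C)C(C)(C)C)c(OC)c3)O2)[C@H](Cc4cc(OC)c(O[Si](C)(C)C(C)(C)C)c(c4)[C@H]5CO[Si](C(C)(C)C)(C(C)(C)C)O[C@@H]5c6ccc(O[Si](C)(C)C(C)(C)C)c(OC)c6)CCl | intermediate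
27 | (4S)-3-(ArA-methyl)-4-(ArB-methyl)oxolan-2-one, C3 epimers (not isolated) | O=C1OC[C@@H](Cc2cc(OC)c(O[Si](C)(C)C(C)(C)C)c(c2)[C@H]3CO[Si](C(C)(C)C)(C(C)(C)C)O[C@@H]3c4ccc(O[Si](C)(C)C(C)(C)C)c(OC)c4)C1Cc5cc(OC)c6c(c5)[C@@H](CO[Si](C)(C)C(C)(C)C)[C@H](c7ccc(O[Si](C)(C)C(C)(C)C)c(OC)c7)O6 | intermediate
28 | (3S,4S)-3-(ArA-methyl)-4-(ArB-methyl)oxolan-2-one | O=C1OC[C@@H](Cc2cc(OC)c(O[Si](C)(C)C(C)(C)C)c(c2)[C@H]3CO[Si](C(C)(C)C)(C(C)(C)C)O[C@@H]3c4ccc(O[Si](C)(C)C(C)(C)C)c(OC)c4)[C@@H]1Cc5cc(OC)c6c(c5)[C@@H](CO[Si](C)(C)C(C)(C)C)[C@H](c7ccc(O[Si](C)(C)C(C)(C)C)c(OC)c7)O6 | intermediate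
29 | CNP0199264.1, (3S,4S)-4-({4-hydroxy-3-[(1S,2S)-1,3-dihydroxy-1-(4-hydroxy-3-methoxyphenyl)propan-2-yl]-5-methoxyphenyl}methyl)-3-{[(2R,3S)-2-(4-hydroxy-3-methoxyphenyl)-3-(hydroxymethyl)-7-methoxy-2,3-dihydro-1-benzofuran-5-yl]methyl}oxolan-2-one | COc1cc([C@@H](O)[C@H](CO)c2cc(C[C@@H]3COC(=O)[C@H]3Cc3cc(OC)c4c(c3)[C@@H](CO)[C@H](c3ccc(O)c(OC)c3)O4)cc(OC)c2O)ccc1O | target

Total step count: 18 steps.
Longest linear sequence: 15 steps (steps 1–6, 9–11, 13–15, 16–18).

Steps most likely to fail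

1. Step 17 (key step). The thiyl radical may abstract hydrogen unselectively, at the allylic stereocentre of 25 or at the benzylic ether C–H bonds of the dihydrobenzofuran and the dioxasilinane, scrambling those centres. Radical addition to the electron-rich styrene may also be so slow that formate or thiolate attacks the chloride before the carboxylate exists. The fallback sets out from 23 and 15 and comes back at 28. Alcohol 23 is coupled with 15 under the Heck conditions of step 16 to give the (E)-styrenyl alcohol F1. F1 is carboxylated with CO2 gas by pure electron transfer, without any hydrogen-atom-transfer catalyst (p-terphenyl, 1,2,2,6,6-pentamethylpiperidine, CO2, H2O, DMF, UV light in flow); the benzylic radical is reduced to the anion and protonated, which should give the γ-hydroxy acid F2 as a C3-epimer mixture. Mitsunobu activation of the primary alcohol (PPh3, diisopropyl azodicarboxylate, THF, 0 °C) then lets the carboxylate form the C5–O1 bond to give 27, and DBU equilibration as in step 17 returns to 28.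

2. Step 16 (Heck coupling). Aryl delivery to the internal alkene carbon and re-addition of palladium hydride may walk the double bond toward the allylic stereocentre, erasing it and creating an allylic chloride. The fallback sets out from 24 and 15 and comes back at 25. Cross-metathesis of 24 with vinylboronic acid pinacol ester (second-generation Hoveyda–Grubbs catalyst, RuCl2(H2IMes)(=CH-C6H4-2-O-iPr), CH2Cl2, 40 °C) should give the (E)-alkenylboronate F3. Suzuki–Miyaura coupling of F3 with 15 (Pd(dppf)Cl2, K3PO4, THF–H2O, 50 °C) gives 25 with the alkene position fixed by the C–B bond.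

3. Step 5 (magnesium anti-aldol). Reversible enolisation and aldolisation of the acidic arylacetyl imide under the amine base may erode the anti selectivity, and addition to the electron-rich aldehyde may be slow. The fallback sets out from 5 and comes back at 12. Acid 5 is attached to (S)-4-benzyl-1,3-oxazolidin-2-one as in step 4 to give the imide F4 (identical to 8). Its preformed Z-boron enolate (Bu2BOTf, i-Pr2NEt, CH2Cl2, −78 °C) is added to aldehyde 9 precomplexed with Et2AlCl; this open-transition-state anti-aldol is kinetically locked and should give the (2R,3S) adduct F5, the same compound as 11. NaBH4 reduction as in step 6 removes the auxiliary and returns to diol 12.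

Further compounds
F1 | step 17 | (2S,3E)-4-ArA-2-(ArB-methyl)but-3-en-1-ol | OC[C@@H](Cc1cc(OC)c(O[Si](C)(C)C(C)(C)C)c(c1)[C@H]2CO[Si](C(C)(C)C)(C(C)(C)C)O[C@@H]2c3ccc(O[Si](C)(C)C(C)(C)C)c(OC)c3)/C=C/c4cc(OC)c5c(c4)[C@@H](CO[Si](C)(C)C(C)(C)C)[C@H](c6ccc(O[Si](C)(C)C(C)(C)C)c(OC)c6)O5
F2 | step 17 | (3S)-2-(ArA-methyl)-3-(ArB-methyl)-4-hydroxybutanoic acid, C2 epimers | OC(=O)C(Cc1cc(OC)c2c(c1)[C@@H](CO[Si](C)(C)C(C)(C)C)[C@H](c3ccc(O[Si](C)(C)C(C)(C)C)c(OC)c3)O2)[C@H](Cc4cc(OC)c(O[Si](C)(C)C(C)(C)C)c(c4)[C@H]5CO[Si](C(C)(C)C)(C(C)(C)C)O[C@@H]5c6ccc(O[Si](C)(C)C(C)(C)C)c(OC)c6)CO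
F3 | step 16 | 2-[(1E,3S)-3-(ArB-methyl)-4-chlorobut-1-en-1-yl]-4,4,5,5-tetramethyl-1,3,2-dioxaborolane | CC1(C)OB(/C=C/[C@H](Cc2cc(OC)c(O[Si](C)(C)C(C)(C)C)c(c2)[C@H]3CO[Si](C(C)(C)C)(C(C)(C)C)O[C@@H]3c4ccc(O[Si](C)(C)C(C)(C)C)c(OC)c4)CCl)OC1(C)C
F4 | step 5 | (S)-4-benzyl-3-{[5-bromo-2-(TBS-oxy)-3-methoxyphenyl]acetyl}-1,3-oxazolidin-2-one (identical to 8) | O=C(Cc1cc(Br)cc(OC)c1O[Si](C)(C)C(C)(C)C)N1[C@@H](Cc2ccccc2)COC1=O
F5 | step 5 | (S)-4-benzyl-3-{(2R,3S)-2-[5-bromo-2-(TBS-oxy)-3-methoxyphenyl]-3-hydroxy-3-[4-(TBS-oxy)-3-methoxyphenyl]propanoyl}-1,3-oxazolidin-2-one (identical to 11, here made via the boron enolate) | O=C([C@H](c1cc(Br)cc(OC)c1O[Si](C)(C)C(C)(C)C)[C@H](O)c1ccc(O[Si](C)(C)C(C)(C)C)c(OC)c1)N1[C@@H](Cc2ccccc2)COC1=O
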